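**Plan**
- Cuts, in retrosynthetic order: the allyl aryl ether O–CH2 bond (Mitsunobu), the side-chain C=C (Horner–Wadsworth–Emmons), O6–C5 (iodoetherification), the C8–side-chain bond (anti-SN2′), C5–CH3 (Stille) and C2–O (desymmetrising oxa-Michael addition).
- Enabling feature: in the carbocycle C1–C2–C3–C4–C5–C8 of the 6-oxabicyclo[3.2.1]octane, quaternary C1 (CH3 and C7H2–O6) lies next to C2–OH, which is cis to C7. With C4 as carbonyl and C2/C8 as β-carbons, this is a prochiral 4-(hydroxymethyl)-4-methylcyclohexa-2,5-dienone whose own C7–OH can carry an oxygen nucleophile to C2.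
- Forward order: the carbocycle comes from benzoic acid (Birch alkylation, bis-allylic oxidation). A temporary dioxaborinane closes in the key step and is exchanged for an acetonide. The C5 methyl and the C8 chain are then added, the oxolane ring C1–C7–O6–C5–C8 closes, and the chain is extended and joined to umbelliferone.
- Stereochemistry: C1 comes from the chiral thiourea (choice of enone arm) and C2 from the C7–O–B tether. A temporary C4 carbinol comes from a CBS reagent, C8 from anti transfer from C4, C5 from intramolecular attack of C7–OH, and the E-alkene from the phosphonate olefination.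

Key step: step 6

Locants C1–C8 and O6 are those of the 6-oxabicyclo[3.2.1]octane core of the target and are used for all intermediates.
Assumption: the quinine-derived thiourea is taken to favour the enone arm that leads to (4aR,8aR)-9. If the sense of induction proves opposite, the pseudo-enantiomeric quinidine-derived thiourea is used with no other change.

**Step 1**
Reactants: 1 benzoic acid
Product: 2 1-methylcyclohexa-2,5-diene-1-carboxylic acid
Conditions: Li, NH3(l)/THF, −78 °C; MeI; then aq. HCl
Reagents that add atoms: iodomethane, IC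
Why: Birch reductive alkylation, in which dissolving-metal reduction of the benzoate gives the dienolate dianion and iodomethane alkylates it at the ipso carbon, creating the (still achiral) quaternary carbon and a skipped 1,4-diene.

**Step 2**
Reactants: 2 1-methylcyclohexa-2,5-diene-1-carboxylic acid
Product: 3 (1-methylcyclohexa-2,5-dien-1-yl)methanol
Conditions: LiAlH4, Et2O, 0 °C → reflux
Reagents that add atoms: none
Why: Hydride reduction of a carboxylic acid with LiAlH4, to which isolated alkenes are inert, gives the neopentyl primary alcohol that becomes C7–OH.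

**Step 3**
Reactants: 3 (1-methylcyclohexa-2,5-dien-1-yl)methanol
Product: 4 tert-butyldimethyl[(1-methylcyclohexa-2,5-dien-1-yl)methoxy]silane
Conditions: TBSCl, imidazole, DMF, rt
Reagents that add atoms: tert-butyldimethylsilyl chloride, CC(C)(C)[Si](C)(C)Cl
Why: Imidazole-promoted silylation masks the primary alcohol, which would otherwise be at risk in the following oxidation.

**Step 4**
Reactants: 4 tert-butyldimethyl[(1-methylcyclohexa-2,5-dien-1-yl)methoxy]silane
Product: 5 4-[(tert-butyldimethylsilyloxy)methyl]-4-methylcyclohexa-2,5-dien-1-one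
Conditions: Rh2(cap)4 (cap = caprolactamate, 1 mol %), t-BuOOH (70% aq.), 1,2-dichloroethane, 40 °C
Reagents that add atoms: tert-butyl hydroperoxide, CC(C)(C)OO
Why: Allylic C–H oxidation by a tert-butylperoxyl radical chain abstracts hydrogen from the doubly allylic C4H2, the only available position, and capture of the dienyl radical at its central carbon (remote from quaternary C1) followed by collapse of the mixed peroxide should give the cross-conjugated dienone, as is usual for Birch alkylation products.

**Step 5**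
Reactants: 5 4-[(tert-butyldimethylsilyloxy)methyl]-4-methylcyclohexa-2,5-dien-1-one
Product: 6 4-(hydroxymethyl)-4-methylcyclohexa-2,5-dien-1-one
Conditions: 48% aq. HF, MeCN, 0 °C
Reagents that add atoms: none
Why: Acidic fluoride desilylation is preferred to basic fluoride because the alkoxide of 6 could expel formaldehyde in a retro-aldol aromatisation to p-cresol, whereas dilute HF is too weak to trigger a dienone–phenol rearrangement.

**Step 6**
Reactants: 6 4-(hydroxymethyl)-4-methylcyclohexa-2,5-dien-1-one; 7 phenylboronic acid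
Product: 9 (4aR,8aR)-4a-methyl-2-phenyl-4,4a,8,8a-tetrahydro-7H-benzo[d][1,3,2]dioxaborinin-7-one (cis-fused; C4 enone C5=C8 intact), via boronic hemiester 8 (not isolated)
Conditions: 7 (1.2 equiv), 1-[3,5-bis(trifluoromethyl)phenyl]-3-[(8α,9S)-6′-methoxycinchonan-9-yl]thiourea (15 mol %), 4 Å molecular sieves, toluene, 0 °C → rt
Reagents that add atoms: phenylboronic acid (7), OB(O)c1ccccc1
Why: Proposed new method: the C7 hydroxyl of 6 condenses reversibly with 7 to the hemiester 8; the thiourea hydrogen-bonds to the dienone carbonyl while the quinuclidine nitrogen engages the remaining B–OH, whose oxygen adds to one β-carbon, and the resulting enol is protonated at C3. The closest known reactions are amine–thiourea-catalysed oxa-Michael additions of boronic acid hemiesters of γ- and δ-hydroxy enones and organocatalytic desymmetrisations of 4,4-disubstituted cyclohexadienones by tethered O- or N-nucleophiles; their combination on a 4-(hydroxymethyl)dienone is not known. The single ring closed is the temporary 1,3,2-dioxaborinane (O–B–O–C7–C1–C2), formed 6-exo-trig with C3 outside the new ring. C1 becomes stereogenic through the catalyst's choice between the two enantiotopic enone arms, and C2 is fixed relative to it because the C7–O–B tether can reach the planar ring only on the face that carries C7, so the C2–O bond is cis to C7. The step needs arm selection (catalyst), single addition (after cyclisation boron has no OH left, so the C5=C8 enone survives) and suppression of formaldehyde loss to p-cresol (the alcohol is esterified on boron and only a weak tertiary amine is present). Molecular sieves and low temperature should hold the product against retro-Michael racemisation.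

**Step 7**
Reactants: 9 (4aR,8aR)-4a-methyl-2-phenyl-4,4a,8,8a-tetrahydro-7H-benzo[d][1,3,2]dioxaborinin-7-one
Product: 11 (4aR,8aR)-2,2,4a-trimethyl-4,4a,8,8a-tetrahydro-7H-benzo[d][1,3]dioxin-7-one, via free diol 10 (not isolated)
Conditions: pinacol (1.1 equiv), Me2C(OMe)2, pyridinium p-toluenesulfonate (cat.), CH2Cl2, rt
Reagents that add atoms: 2,2-dimethoxypropane, COC(C)(C)OC
Why: Boronate transesterification to the pinacol ester frees the diol and acid-catalysed transketalisation traps it at once as the cis-fused 1,3-dioxane, so the equilibrium is pulled forward, the β-hydroxy ketone meets neither base nor peroxide, and boron is removed before the cross-coupling.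

**Step 8**
Reactants: 11 (4aR,8aR)-2,2,4a-trimethyl-4,4a,8,8a-tetrahydro-7H-benzo[d][1,3]dioxin-7-one
Product: 12 (4aR,8aR)-6-iodo-2,2,4a-trimethyl-4,4a,8,8a-tetrahydro-7H-benzo[d][1,3]dioxin-7-one
Conditions: I2, pyridine, CH2Cl2, 0 °C → rt
Reagents that add atoms: iodine, [I][I]
Why: Pyridine-promoted α-iodination of an enone (Baylis–Hillman-type addition of pyridine at C8, iodination of the enolate at C5, elimination) is established for 4,4-disubstituted cyclohexenones and functionalises only the vinylic α-carbon C5.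

**Step 9**
Reactants: 12 (4aR,8aR)-6-iodo-2,2,4a-trimethyl-4,4a,8,8a-tetrahydro-7H-benzo[d][1,3]dioxin-7-one
Product: 13 (4aR,8aR)-2,2,4a,6-tetramethyl-4,4a,8,8a-tetrahydro-7H-benzo[d][1,3]dioxin-7-one
Conditions: SnMe4, PdCl2(PhCN)2 (5 mol %), AsPh3, CuI (10 mol %), NMP, 80 °C
Reagents that add atoms: tetramethylstannane, C[Sn](C)(C)C
Why: Stille cross-coupling of an α-iodoenone in its base-free AsPh3/CuI variant transfers methyl to C5 without exposing the β-alkoxy ketone to base that could cause E1cB loss of the C2 oxygen.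

**Step 10**
Reactants: 13 (4aR,8aR)-2,2,4a,6-tetramethyl-4,4a,8,8a-tetrahydro-7H-benzo[d][1,3]dioxin-7-one
Product: 14 (4aR,7R,8aR)-2,2,4a,6-tetramethyl-4a,7,8,8a-tetrahydro-4H-benzo[d][1,3]dioxin-7-ol (C4–OH trans to C2–O and C7)
Conditions: (S)-2-methyl-CBS-oxazaborolidine (20 mol %), BH3·SMe2, THF, −30 °C; MeOH, aqueous work-up
Reagents that add atoms: none
Why: Corey–Bakshi–Shibata reduction, in which the α-methylated alkenyl arm acts as the large and C3H2 as the small substituent, so the (S)-catalyst should deliver hydride to the face cis to C7 and give the (7R)-allylic alcohol under reagent control with clean 1,2-selectivity.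

**Step 11**
Reactants: 14 (4aR,7R,8aR)-2,2,4a,6-tetramethyl-4a,7,8,8a-tetrahydro-4H-benzo[d][1,3]dioxin-7-ol
Product: 15 (4aR,7R,8aR)-2,2,4a,6-tetramethyl-4a,7,8,8a-tetrahydro-4H-benzo[d][1,3]dioxin-7-yl pyridine-2-carboxylate
Conditions: picolinic acid, DCC, DMAP (cat.), CH2Cl2, rt
Reagents that add atoms: picolinic acid, OC(=O)c1ccccn1
Why: Steglich esterification installs, with retention at C4, a chelating picolinoxy leaving group known to steer alkylcopper reagents to the γ-position.

**Step 12**
Reactants: 15 (4aR,7R,8aR)-2,2,4a,6-tetramethyl-4a,7,8,8a-tetrahydro-4H-benzo[d][1,3]dioxin-7-yl pyridine-2-carboxylate; 16 2-(2-bromoethyl)-2-methyl-1,3-dioxolane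
Product: 18 (4aR,5S,8aR)-2,2,4a,6-tetramethyl-5-[2-(2-methyl-1,3-dioxolan-2-yl)ethyl]-4a,5,8,8a-tetrahydro-4H-benzo[d][1,3]dioxine (chain at C8 cis to C7; alkene C4=C5), via Grignard reagent 17 (not isolated)
Conditions: 16, Mg, THF, 25 °C; CuBr·SMe2 (1 equiv per 17), THF, −40 °C; then 15, −40 → 0 °C; aqueous work-up
Reagents that add atoms: 2-(2-bromoethyl)-2-methyl-1,3-dioxolane (16), CC1(CCBr)OCCO1
Why: Copper-mediated anti-SN2′ allylic substitution of a picolinate, in which MgBr2 chelation activates the leaving group and the alkylcopper attacks γ-carbon C8 on the face opposite the C4–O bond, so the C4 configuration is transferred to C8 while the alkene moves to C4=C5 and the masked methyl ketone arrives with the chain.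

**Step 13**
Reactants: 18 (4aR,5S,8aR)-2,2,4a,6-tetramethyl-5-[2-(2-methyl-1,3-dioxolan-2-yl)ethyl]-4a,5,8,8a-tetrahydro-4H-benzo[d][1,3]dioxine
Product: 19 4-[(1S,5R,6R)-5-hydroxy-6-(hydroxymethyl)-2,6-dimethylcyclohex-2-en-1-yl]butan-2-one
Conditions: 1 M HCl, THF, rt
Reagents that add atoms: water, O
Why: Acid-catalysed ketal hydrolysis removes the acetonide and the dioxolane in one operation, under conditions too mild to protonate the trisubstituted C4=C5 alkene, and touches no stereocentre.

**Step 14**
Reactants: 19 4-[(1S,5R,6R)-5-hydroxy-6-(hydroxymethyl)-2,6-dimethylcyclohex-2-en-1-yl]butan-2-one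
Product: 20 4-[(1R,2R,4R,5R,8R)-2-hydroxy-4-iodo-1,5-dimethyl-6-oxabicyclo[3.2.1]octan-8-yl]butan-2-one (C4–I trans to O6)
Conditions: NIS (1.05 equiv), MeCN, 0 °C, dark
Reagents that add atoms: N-iodosuccinimide, O=C1CCC(=O)N1I
Why: Iodoetherification (5-exo, Markovnikov, the ether counterpart of the iodolactonisation of cyclohex-3-enecarboxylic acids) forms the iodonium ion on the face opposite C7 and lets axial C7–OH attack tertiary C5 from behind, which sets C5, whereas C2–OH is equatorial in that half-chair and could only close a more strained 7-oxabicyclo[2.2.1]heptane through a boat.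

**Step 15**
Reactants: 20 4-[(1R,2R,4R,5R,8R)-2-hydroxy-4-iodo-1,5-dimethyl-6-oxabicyclo[3.2.1]octan-8-yl]butan-2-one
Product: 21 4-[(1R,2R,5S,8R)-2-hydroxy-1,5-dimethyl-6-oxabicyclo[3.2.1]octan-8-yl]butan-2-one
Conditions: Bu3SnH, AIBN (cat.), toluene, 80 °C
Reagents that add atoms: none
Why: Radical-chain hydrodeiodination removes the auxiliary C4 iodide, since the secondary radical is quenched by the stannane far faster than it could fragment or add to the remote ketone, and no stereocentre of the target is involved.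

**Step 16**
Reactants: 21 4-[(1R,2R,5S,8R)-2-hydroxy-1,5-dimethyl-6-oxabicyclo[3.2.1]octan-8-yl]butan-2-one
Product: 22 ethyl (2E)-5-[(1R,2R,5S,8R)-2-hydroxy-1,5-dimethyl-6-oxabicyclo[3.2.1]octan-8-yl]-3-methylpent-2-enoate
Conditions: (EtO)2P(O)CH2CO2Et, NaH, THF, 0 → 50 °C
Reagents that add atoms: triethyl phosphonoacetate, CCOC(=O)CP(=O)(OCC)OCC
Why: Horner–Wadsworth–Emmons olefination of a methyl ketone with a stabilised phosphonate anion, which is too weakly basic to deprotonate C2–OH, is reversible at the addition stage and should favour the E-enoate (chain trans to the ester), the minor Z-isomer being removed by chromatography.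

**Step 17**
Reactants: 22 ethyl (2E)-5-[(1R,2R,5S,8R)-2-hydroxy-1,5-dimethyl-6-oxabicyclo[3.2.1]octan-8-yl]-3-methylpent-2-enoate
Product: 23 (1R,2R,5S,8R)-8-[(3E)-5-hydroxy-3-methylpent-3-en-1-yl]-1,5-dimethyl-6-oxabicyclo[3.2.1]octan-2-ol
Conditions: i-Bu2AlH (4 equiv), CH2Cl2, −78 °C; aq. potassium sodium tartrate
Reagents that add atoms: none
Why: 1,2-Reduction of the α,β-unsaturated ester with excess i-Bu2AlH (one equivalent is consumed by C2–OH) gives the E-allylic alcohol without affecting the alkene geometry or the ether bridge.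

**Step 18**
Reactants: 23 (1R,2R,5S,8R)-8-[(3E)-5-hydroxy-3-methylpent-3-en-1-yl]-1,5-dimethyl-6-oxabicyclo[3.2.1]octan-2-ol; 24 umbelliferone
Product: 25 7-{[(2E)-5-[(1R,2R,5S,8R)-2-hydroxy-1,5-dimethyl-6-oxabicyclo[3.2.1]octan-8-yl]-3-methylpent-2-en-1-yl]oxy}-2H-chromen-2-one (target)
Conditions: 24, PPh3, DIAD, THF, 0 °C → rt
Reagents that add atoms: umbelliferone (24), O=c1ccc2ccc(O)cc2o1
Why: Mitsunobu etherification, in which the acidic phenol displaces the oxyphosphonium salt of the unhindered primary allylic alcohol in an SN2 sense while the equatorial C2–OH next to quaternary C1 is too hindered to be activated, so no protecting group is needed.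

**Compound list**
1 | benzoic acid | OC(=O)c1ccccc1 | starting material
2 | 1-methylcyclohexa-2,5-diene-1-carboxylic acid | CC1(C(=O)O)C=CCC=C1 | intermediate
3 | (1-methylcyclohexa-2,5-dien-1-yl)methanol | CC1(CO)C=CCC=C1 | intermediate
4 | tert-butyldimethyl[(1-methylcyclohexa-2,5-dien-1-yl)methoxy]silane | CC1(CO[Si](C)(C)C(C)(C)C)C=CCC=C1 | intermediate
5 | 4-[(tert-butyldimethylsilyloxy)methyl]-4-methylcyclohexa-2,5-dien-1-one | CC1(CO[Si](C)(C)C(C)(C)C)C=CC(=O)C=C1 | intermediate
6 | 4-(hydroxymethyl)-4-methylcyclohexa-2,5-dien-1-one | CC1(CO)C=CC(=O)C=C1 | intermediate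
7 | phenylboronic acid | OB(O)c1ccccc1 | starting material
8 | (1-methyl-4-oxocyclohexa-2,5-dien-1-yl)methyl hydrogen phenylboronate | CC1(COB(O)c2ccccc2)C=CC(=O)C=C1 | intermediate
9 | (4aR,8aR)-4a-methyl-2-phenyl-4,4a,8,8a-tetrahydro-7H-benzo[d][1,3,2]dioxaborinin-7-one | C[C@]12C=CC(=O)C[C@H]1OB(c1ccccc1)OC2 | intermediate
10 | (4R,5R)-5-hydroxy-4-(hydroxymethyl)-4-methylcyclohex-2-en-1-one | C[C@]1(CO)C=CC(=O)C[C@H]1O | intermediate
11 | (4aR,8aR)-2,2,4a-trimethyl-4,4a,8,8a-tetrahydro-7H-benzo[d][1,3]dioxin-7-one | C[C@]12C=CC(=O)C[C@H]1OC(C)(C)OC2 | intermediate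
12 | (4aR,8aR)-6-iodo-2,2,4a-trimethyl-4,4a,8,8a-tetrahydro-7H-benzo[d][1,3]dioxin-7-one | C[C@]12C=C(I)C(=O)C[C@H]1OC(C)(C)OC2 | intermediate
13 | (4aR,8aR)-2,2,4a,6-tetramethyl-4,4a,8,8a-tetrahydro-7H-benzo[d][1,3]dioxin-7-one | C[C@]12C=C(C)C(=O)C[C@H]1OC(C)(C)OC2 | intermediate
14 | (4aR,7R,8aR)-2,2,4a,6-tetramethyl-4a,7,8,8a-tetrahydro-4H-benzo[d][1,3]dioxin-7-ol | C[C@]12C=C(C)[C@H](O)C[C@H]1OC(C)(C)OC2 | intermediate
15 | (4aR,7R,8aR)-2,2,4a,6-tetramethyl-4a,7,8,8a-tetrahydro-4H-benzo[d][1,3]dioxin-7-yl pyridine-2-carboxylate | C[C@]12C=C(C)[C@H](OC(=O)c3ccccn3)C[C@H]1OC(C)(C)OC2 | intermediate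
16 | 2-(2-bromoethyl)-2-methyl-1,3-dioxolane | CC1(CCBr)OCCO1 | starting material
17 | [2-(2-methyl-1,3-dioxolan-2-yl)ethyl]magnesium bromide | CC1(CC[Mg]Br)OCCO1 | intermediate
18 | (4aR,5S,8aR)-2,2,4a,6-tetramethyl-5-[2-(2-methyl-1,3-dioxolan-2-yl)ethyl]-4a,5,8,8a-tetrahydro-4H-benzo[d][1,3]dioxine | C[C@]12[C@@H](CCC3(C)OCCO3)C(C)=CC[C@H]1OC(C)(C)OC2 | intermediate
19 | 4-[(1S,5R,6R)-5-hydroxy-6-(hydroxymethyl)-2,6-dimethylcyclohex-2-en-1-yl]butan-2-one | C[C@]1(CO)[C@@H](CCC(C)=O)C(C)=CC[C@H]1O | intermediate
20 | 4-[(1R,2R,4R,5R,8R)-2-hydroxy-4-iodo-1,5-dimethyl-6-oxabicyclo[3.2.1]octan-8-yl]butan-2-one | CC(=O)CC[C@@H]1[C@]2(C)CO[C@@]1(C)[C@H](I)C[C@H]2O | intermediate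
21 | 4-[(1R,2R,5S,8R)-2-hydroxy-1,5-dimethyl-6-oxabicyclo[3.2.1]octan-8-yl]butan-2-one | CC(=O)CC[C@@H]1[C@]2(C)CO[C@@]1(C)CC[C@H]2O | intermediate
22 | ethyl (2E)-5-[(1R,2R,5S,8R)-2-hydroxy-1,5-dimethyl-6-oxabicyclo[3.2.1]octan-8-yl]-3-methylpent-2-enoate | C/C(=C\C(=O)OCC)CC[C@@H]1[C@]2(C)CO[C@@]1(C)CC[C@H]2O | intermediate
23 | (1R,2R,5S,8R)-8-[(3E)-5-hydroxy-3-methylpent-3-en-1-yl]-1,5-dimethyl-6-oxabicyclo[3.2.1]octan-2-ol | C/C(=C\CO)CC[C@@H]1[C@]2(C)CO[C@@]1(C)CC[C@H]2O | intermediate
24 | umbelliferone (7-hydroxy-2H-chromen-2-one) | O=c1ccc2ccc(O)cc2o1 | starting material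
25 | 7-{[(2E)-5-[(1R,2R,5S,8R)-2-hydroxy-1,5-dimethyl-6-oxabicyclo[3.2.1]octan-8-yl]-3-methylpent-2-en-1-yl]oxy}-2H-chromen-2-one | C/C(=C\COc1ccc2ccc(=O)oc2c1)CC[C@@H]1[C@]2(C)CO[C@@]1(C)CC[C@H]2O | target

Total step count: 18. Longest linear sequence: 18 steps from 1 (7, 16 and 24 are purchased).

**Steps most likely to fail**

**1. Step 6.**
- What may go wrong: discrimination between the two enone arms may be weak, and addition to the cross-conjugated dienone may be slow. Retro-Michael equilibration may erode the enantiomeric purity, or formaldehyde may be lost with aromatisation.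
- Fallback (known reaction types): it sets out from 3 and brings the oxygen to C2 at the diene oxidation level.
- Hydroxyl-directed catalytic asymmetric epoxidation of the homoallylic alcohol (VO(Oi-Pr)3, a chiral C2-symmetric bishydroxamic acid ligand, cumene hydroperoxide, toluene) desymmetrises the diene. It places the oxirane on the face of C7, giving the syn-epoxy alcohol F1.
- LiAlH4 opens the oxirane at C3, the carbon remote from the quaternary centre, to the cis-diol F2.
- Me2C(OMe)2 with pyridinium p-toluenesulfonate gives the alkene acetonide F3.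
- Allylic oxidation of its only allylic CH2 (C4) under the conditions of step 4 leads to 11, where the route is rejoined.

**2. Step 12.**
- What may go wrong: approach of the copper reagent to C8, next to quaternary C1 and on the concave face of the cis-fused bicycle, may be slow. Direct substitution at C4 or attack at the ester carbonyl could then compete.
- Fallback: it sets out from 13 and delivers the nucleophile from the leaving group itself.
- Luche reduction (NaBH4, CeCl3·7H2O, MeOH, −78 °C), with hydride expected on the convex face, gives the epimeric (7S)-allylic alcohol F4.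
- DCC/DMAP esterification with 2-(diphenylphosphanyl)benzoic acid gives the phosphine-bearing ester F5.
- Phosphine-directed syn-SN2′ substitution with 17 and CuBr·SMe2 in Et2O places the chain on the C7 face, in a half-chair whose axial C1 methyl points to the opposite face.
- The sequence comes back at 18 and also makes the reagent-controlled reduction of step 10 unnecessary.

**3. Step 14.**
- What may go wrong: ring closure by C2–OH instead of C7–OH, through the alternative half-chair, would divert material to an oxanorbornane skeleton.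
- Fallback: it sets out from 19 and differentiates the two hydroxyls first.
- TESCl, imidazole and DMAP in DMF give the bis(triethylsilyl) ether F6.
- Pyridinium p-toluenesulfonate in MeOH/CH2Cl2 at 0 °C cleaves the primary silyl ether selectively to the C2-silylated alcohol F7.
- NIS in MeCN can then close only the C7–O–C5 bridge, giving the silylated iodo ether F8.
- Bu3SnH/AIBN gives the silylated bicyclic ketone F9, and HF·pyridine in THF returns to the route at 21.

**Further compounds**
F1 | step 6 | [(1S,2R,6R)-2-methyl-7-oxabicyclo[4.1.0]hept-3-en-2-yl]methanol | C[C@]1(CO)C=CC[C@H]2O[C@@H]12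
F2 | step 6 | (1R,2R)-2-(hydroxymethyl)-2-methylcyclohex-3-en-1-ol | C[C@]1(CO)C=CCC[C@H]1O
F3 | step 6 | (4aR,8aR)-2,2,4a-trimethyl-4a,7,8,8a-tetrahydro-4H-benzo[d][1,3]dioxine | C[C@]12C=CCC[C@H]1OC(C)(C)OC2
F4 | step 12 | (4aR,7S,8aR)-2,2,4a,6-tetramethyl-4a,7,8,8a-tetrahydro-4H-benzo[d][1,3]dioxin-7-ol | C[C@]12C=C(C)[C@@H](O)C[C@H]1OC(C)(C)OC2
F5 | step 12 | (4aR,7S,8aR)-2,2,4a,6-tetramethyl-4a,7,8,8a-tetrahydro-4H-benzo[d][1,3]dioxin-7-yl 2-(diphenylphosphanyl)benzoate | C[C@]12C=C(C)[C@@H](OC(=O)c3ccccc3P(c3ccccc3)c3ccccc3)C[C@H]1OC(C)(C)OC2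
F6 | step 14 | 4-[(1S,5R,6R)-2,6-dimethyl-5-(triethylsilyloxy)-6-(triethylsilyloxymethyl)cyclohex-2-en-1-yl]butan-2-one | C[C@]1(CO[Si](CC)(CC)CC)[C@@H](CCC(C)=O)C(C)=CC[C@H]1O[Si](CC)(CC)CC
F7 | step 14 | 4-[(1S,5R,6R)-6-(hydroxymethyl)-2,6-dimethyl-5-(triethylsilyloxy)cyclohex-2-en-1-yl]butan-2-one | C[C@]1(CO)[C@@H](CCC(C)=O)C(C)=CC[C@H]1O[Si](CC)(CC)CC
F8 | step 14 | 4-[(1R,2R,4R,5R,8R)-4-iodo-1,5-dimethyl-2-(triethylsilyloxy)-6-oxabicyclo[3.2.1]octan-8-yl]butan-2-one | CC(=O)CC[C@@H]1[C@]2(C)CO[C@@]1(C)[C@H](I)C[C@H]2O[Si](CC)(CC)CC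
F9 | step 14 | 4-[(1R,2R,5S,8R)-1,5-dimethyl-2-(triethylsilyloxy)-6-oxabicyclo[3.2.1]octan-8-yl]butan-2-one | CC(=O)CC[C@@H]1[C@]2(C)CO[C@@]1(C)CC[C@H]2O[Si](CC)(CC)CC
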